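**Plan**

1. Ring letters: A = para-phenylene ring, B = phenol ring bearing the A–O ether, C = 1,2,3-trisubstituted phenol ring, D = meta-phenylene ring. The target is achiral, so no stereocentre has to be set; the only stereo element on the way, the E-alkene of 10, is erased in step 8.
2. Retrosynthetic cuts, in order: the two O–CH3 bonds (phenol protection); the bond between the ring A carbon para to the A–O–B oxygen and the adjacent CH2 of the A–C bridge, which opens the 18-membered ring to an aryl bromide and a primary alkyl bromide; the CH2–CH2 bond of the B–D bridge (made as an alkene); the two diaryl ether C–O bonds.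
3. Forward: all four benzene rings are bought. Ether A–O–B (step 1) and ether C–O–D (step 2) are made on separate halves. The C–D half is armed as a benzylic phosphonate with a vinyl group on ring C (steps 3–5) and joined to the A–B half through the B–D bridge (step 6). The vinyl group becomes CH2CH2Br and the alkene is saturated (steps 7–9). The macrocycle, the only ring that is made, is closed (step 10) and the phenols are freed (step 11).
4. Feature that makes the ring closure possible: the ring A carbon of the cut bond is para to the ether oxygen on a ring with no other substituent, so it arrives as a C–Br bond with the purchased ring; its partner is a primary, homobenzylic CH2 on ring C. Both carbons are electrophilic and are united by a nickel/radical reductive coupling with no organometallic reagent made beforehand. The bromine fixes the reacting site on ring A, which avoids the seven-membered closure onto ring D (ortho to the C–O–D oxygen) that cationic chemistry at this CH2 would favour.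

Key step: step 10

**Route**

Step 1
Reactants: 1 isovanillin (3-hydroxy-4-methoxybenzaldehyde); 2 4-bromophenylboronic acid
Product: 3 3-(4-bromophenoxy)-4-methoxybenzaldehyde
Conditions: Cu(OAc)2 (20 mol %), pyridine (3 equiv), 4 Å MS, O2 (1 atm), CH2Cl2, rt
Reagents that add atoms: none
Why: Chan–Lam–Evans coupling, in which the aryl group passes from boron to the copper phenoxide of 1 and C–O reductive elimination from the oxidised copper centre should give the diaryl ether at room temperature, where the aldehyde and the C–Br bond are inert.

Step 2
Reactants: 4 3-hydroxybenzyl alcohol [3-(hydroxymethyl)phenol]; 5 2-fluoro-3-methoxybenzaldehyde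
Product: 6 2-[3-(hydroxymethyl)phenoxy]-3-methoxybenzaldehyde
Conditions: K2CO3 (2 equiv), DMA, 120 °C
Reagents that add atoms: none
Why: Nucleophilic aromatic substitution (SNAr, addition–elimination), in which the phenoxide of 4 adds to the fluorine-bearing carbon of 5, the ortho formyl group stabilises the Meisenheimer intermediate, fluoride leaves, and K2CO3 ionises the phenol but not the benzylic alcohol.

Step 3
Reactants: 6 2-[3-(hydroxymethyl)phenoxy]-3-methoxybenzaldehyde
Product: 7 [3-(2-ethenyl-6-methoxyphenoxy)phenyl]methanol
Conditions: Ph3PCH3Br (2.5 equiv), KOtBu (2.4 equiv), THF, 0 °C to rt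
Reagents that add atoms: methyltriphenylphosphonium bromide, C[P+](c1ccccc1)(c1ccccc1)c1ccccc1.[Br-]
Why: Wittig methylenation, in which the non-stabilised ylide should convert the aryl aldehyde into the terminal alkene through an oxaphosphetane while the extra base only holds the benzylic alcohol as its alkoxide until work-up.

Step 4
Reactants: 7 [3-(2-ethenyl-6-methoxyphenoxy)phenyl]methanol
Product: 8 2-[3-(bromomethyl)phenoxy]-1-ethenyl-3-methoxybenzene
Conditions: CBr4 (1.3 equiv), PPh3 (1.3 equiv), CH2Cl2, 0 °C
Reagents that add atoms: carbon tetrabromide, BrC(Br)(Br)Br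
Why: Appel reaction, in which the alcohol is activated as an alkoxyphosphonium ion and displaced by bromide (SN2 at the benzylic carbon) under neutral conditions that should leave the styrene and the ethers untouched.

Step 5
Reactants: 8 2-[3-(bromomethyl)phenoxy]-1-ethenyl-3-methoxybenzene
Product: 9 diethyl {[3-(2-ethenyl-6-methoxyphenoxy)phenyl]methyl}phosphonate
Conditions: P(OEt)3 (neat, 3 equiv), BHT (1 mol %), 100 °C
Reagents that add atoms: triethyl phosphite, CCOP(OCC)OCC
Why: Michaelis–Arbuzov reaction, in which phosphorus attacks the benzylic bromide (SN2) and bromide dealkylates the phosphonium ion, at a temperature below that at which the inhibited styrene should polymerise.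

Step 6
Reactants: 9 diethyl {[3-(2-ethenyl-6-methoxyphenoxy)phenyl]methyl}phosphonate; 3 3-(4-bromophenoxy)-4-methoxybenzaldehyde
Product: 10 2-(4-bromophenoxy)-4-[(E)-2-[3-(2-ethenyl-6-methoxyphenoxy)phenyl]ethenyl]-1-methoxybenzene
Conditions: KOtBu (1.2 equiv), THF, 0 °C to rt
Reagents that add atoms: none
Why: Horner–Wadsworth–Emmons olefination, in which the benzylic phosphonate anion adds reversibly to the aldehyde and syn-elimination of diethyl phosphate from the less crowded oxaphosphetane should give the E-alkene (thermodynamic control), a geometry of no consequence because the alkene is saturated in step 8.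

Step 7
Reactants: 10 2-(4-bromophenoxy)-4-[(E)-2-[3-(2-ethenyl-6-methoxyphenoxy)phenyl]ethenyl]-1-methoxybenzene
Product: 12 2-[2-[3-[(E)-2-[3-(4-bromophenoxy)-4-methoxyphenyl]ethenyl]phenoxy]-3-methoxyphenyl]ethanol, via alkylborane 11 (not isolated)
Conditions: 9-BBN (1.3 equiv), THF, 0 °C to rt; then NaOH (3 M aq), H2O2 (30 %), 0 °C to rt
Reagents that add atoms: 9-borabicyclo[3.3.1]nonane, B1C2CCCC1CCC2 (its atoms stay in 11 only); hydrogen peroxide, OO (the oxygen of 12)
Why: Hydroboration–oxidation, in which 9-BBN should place boron on the terminal carbon of the monosubstituted vinyl group (anti-Markovnikov, steric control) far faster than it attacks the 1,2-diaryl alkene, and alkaline H2O2 replaces boron by OH.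

Step 8
Reactants: 12 2-[2-[3-[(E)-2-[3-(4-bromophenoxy)-4-methoxyphenyl]ethenyl]phenoxy]-3-methoxyphenyl]ethanol
Product: 13 2-[2-[3-[2-[3-(4-bromophenoxy)-4-methoxyphenyl]ethyl]phenoxy]-3-methoxyphenyl]ethanol
Conditions: TsNHNH2 (6 equiv, in portions), NaOAc (6 equiv), THF/H2O 1:1, reflux
Reagents that add atoms: none
Why: Diimide reduction, in which HN=NH released from the sulfonyl hydrazide transfers two hydrogens to the C=C bond in a concerted, metal-free step, so the aryl C–Br bond that hydrogenation over palladium would endanger should survive.

Step 9
Reactants: 13 2-[2-[3-[2-[3-(4-bromophenoxy)-4-methoxyphenyl]ethyl]phenoxy]-3-methoxyphenyl]ethanol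
Product: 14 2-(4-bromophenoxy)-4-[2-[3-[2-(2-bromoethyl)-6-methoxyphenoxy]phenyl]ethyl]-1-methoxybenzene
Conditions: CBr4 (1.3 equiv), PPh3 (1.3 equiv), CH2Cl2, 0 °C to rt
Reagents that add atoms: carbon tetrabromide, BrC(Br)(Br)Br
Why: Appel reaction, in which bromide displaces the alkoxyphosphonium ion at the primary carbon (SN2) under neutral conditions, so elimination to the styrene is not expected.

Step 10
Reactants: 14 2-(4-bromophenoxy)-4-[2-[3-[2-(2-bromoethyl)-6-methoxyphenoxy]phenyl]ethyl]-1-methoxybenzene
Product: 15 marchantin C di-O-methyl ether (the target macrocycle with both phenolic OH as OCH3)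
Conditions: NiBr2(dme) (30 mol %; dme = 1,2-dimethoxyethane), 4,4'-di-tert-butyl-2,2'-bipyridine (30 mol %), Zn dust (4 equiv), DMA, 60 °C; 14 added by syringe pump over 12 h to a final 2 mM
Reagents that add atoms: none
Why: Proposed new method: the intermolecular nickel-catalysed reductive coupling of an aryl bromide with a primary alkyl bromide (cross-electrophile coupling) is the closest known reaction type, and its use to close a large ring in this compound class is the untested part. Mechanism: zerovalent nickel bound to the bipyridine inserts into the sp2 C–Br bond of ring A, a monovalent nickel bromide abstracts the bromine atom of the CH2CH2Br arm on ring C, the primary 2-arylethyl radical is captured by the aryl nickel bromide (divalent nickel), reductive elimination from trivalent nickel forms the aryl–CH2 bond, and Zn returns nickel to its low-valent states. Ring closure: one 18-membered ring is closed end to end by radical capture at the nickel centre on ring A followed by C–C reductive elimination, not by radical addition to an arene, so no exo or endo mode applies, and slow addition at 2 mM should favour it over chain growth. No stereocentre is formed. The selectivity needed is cross- over homo-coupling, secured by the two different activation modes (two-electron insertion at the sp2 C–Br bond, halogen-atom abstraction at the sp3 C–Br bond), and ring A over ring D, secured because the bromine fixes the reacting carbon para to the A–O–B oxygen, whereas a cation at this CH2 would close a seven-membered ring onto ring D. The 1,2-aryl shift open to the 2-arylethyl radical is degenerate (both CH2 groups become equivalent), so it cannot scramble the bridge, and the diaryl ether C–O bonds are not expected to react with nickel/bipyridine at 60 °C.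

Step 11
Reactants: 15 marchantin C di-O-methyl ether
Product: 16 marchantin C
Conditions: BBr3 (6 equiv), CH2Cl2, −78 °C to rt; then H2O
Reagents that add atoms: none
Why: Lewis acid ether cleavage, in which BBr3 coordinates each methoxy oxygen and bromide removes the methyl group by SN2, while the diaryl ether oxygens carry no sp3 carbon and should stay intact, and aqueous work-up frees the two phenols.

**Compound list**

1 | isovanillin (3-hydroxy-4-methoxybenzaldehyde) | COc1ccc(C=O)cc1O | starting material
2 | 4-bromophenylboronic acid | OB(O)c1ccc(Br)cc1 | starting material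
3 | 3-(4-bromophenoxy)-4-methoxybenzaldehyde | COc1ccc(C=O)cc1Oc1ccc(Br)cc1 | intermediate
4 | 3-hydroxybenzyl alcohol | OCc1cccc(O)c1 | starting material
5 | 2-fluoro-3-methoxybenzaldehyde | COc1cccc(C=O)c1F | starting material
6 | 2-[3-(hydroxymethyl)phenoxy]-3-methoxybenzaldehyde | COc1cccc(C=O)c1Oc1cccc(CO)c1 | intermediate
7 | [3-(2-ethenyl-6-methoxyphenoxy)phenyl]methanol | COc1cccc(C=C)c1Oc1cccc(CO)c1 | intermediate
8 | 2-[3-(bromomethyl)phenoxy]-1-ethenyl-3-methoxybenzene | COc1cccc(C=C)c1Oc1cccc(CBr)c1 | intermediate
9 | diethyl {[3-(2-ethenyl-6-methoxyphenoxy)phenyl]methyl}phosphonate | COc1cccc(C=C)c1Oc1cccc(CP(=O)(OCC)OCC)c1 | intermediate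
10 | 2-(4-bromophenoxy)-4-[(E)-2-[3-(2-ethenyl-6-methoxyphenoxy)phenyl]ethenyl]-1-methoxybenzene | COc1cccc(C=C)c1Oc1cccc(/C=C/c2ccc(OC)c(Oc3ccc(Br)cc3)c2)c1 | intermediate
11 | 9-[2-[2-[3-[(E)-2-[3-(4-bromophenoxy)-4-methoxyphenyl]ethenyl]phenoxy]-3-methoxyphenyl]ethyl]-9-borabicyclo[3.3.1]nonane (alkylborane, not isolated) | COc1cccc(CCB2C3CCCC2CCC3)c1Oc1cccc(/C=C/c2ccc(OC)c(Oc3ccc(Br)cc3)c2)c1 | intermediate
12 | 2-[2-[3-[(E)-2-[3-(4-bromophenoxy)-4-methoxyphenyl]ethenyl]phenoxy]-3-methoxyphenyl]ethanol | COc1cccc(CCO)c1Oc1cccc(/C=C/c2ccc(OC)c(Oc3ccc(Br)cc3)c2)c1 | intermediate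
13 | 2-[2-[3-[2-[3-(4-bromophenoxy)-4-methoxyphenyl]ethyl]phenoxy]-3-methoxyphenyl]ethanol | COc1cccc(CCO)c1Oc1cccc(CCc2ccc(OC)c(Oc3ccc(Br)cc3)c2)c1 | intermediate
14 | 2-(4-bromophenoxy)-4-[2-[3-[2-(2-bromoethyl)-6-methoxyphenoxy]phenyl]ethyl]-1-methoxybenzene | COc1cccc(CCBr)c1Oc1cccc(CCc2ccc(OC)c(Oc3ccc(Br)cc3)c2)c1 | intermediate
15 | marchantin C di-O-methyl ether | COc1ccc2cc1Oc1ccc(cc1)CCc1cccc(OC)c1Oc1cccc(c1)CC2 | intermediate
16 | marchantin C | Oc1ccc2cc1Oc1ccc(cc1)CCc1cccc(O)c1Oc1cccc(c1)CC2 | target

**Count and risks**

Total step count: 11. Longest linear sequence: 10 steps (steps 2 to 11, from 4 and 5).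

The three steps most likely to fail:

1. Step 10 (proposed new method). Chain growth by intermolecular aryl–alkyl coupling, hydrodebromination of either C–Br bond, and loss of HBr from the 2-arylethyl arm by β-hydride elimination at nickel may outrun ring closure. The fallback uses known chemistry, a B-alkyl Suzuki–Miyaura macrocyclisation, in which a two-electron palladium cycle and a preformed alkylborane replace the radical nickel cycle. It sets out from 14. KOtBu in THF at 0 °C should remove HBr (E2) to give the styrene 2-(4-bromophenoxy)-4-[2-[3-(2-ethenyl-6-methoxyphenoxy)phenyl]ethyl]-1-methoxybenzene F1. Hydroboration of F1 with 9-BBN in THF should give the alkylborane 9-[2-[2-[3-[2-[3-(4-bromophenoxy)-4-methoxyphenyl]ethyl]phenoxy]-3-methoxyphenyl]ethyl]-9-borabicyclo[3.3.1]nonane F2. This solution would be added slowly to Pd(dppf)Cl2 (10 mol %) and Cs2CO3 in THF/DMF/H2O at 70 °C (final 2 mM). Zerovalent palladium inserts into the ring A C–Br bond, the hydroxide-activated borane transfers its primary alkyl group, and reductive elimination closes the ring. The fallback comes back to the route at 15.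

2. Step 2. Addition–elimination may be slow at a fluoride flanked by two ortho substituents and activated by a single formyl group, and base-induced disproportionation of the aldehyde may set in at the temperature needed. The fallback sets out from 4 and is a copper-catalysed Ullmann-type C–O coupling with commercial 2-bromo-3-methoxybenzaldehyde (CuI 10 mol %, N,N-dimethylglycine 30 mol %, Cs2CO3, dioxane, 100 °C). The ortho formyl group assists the copper insertion, and the phenol, not the aliphatic alcohol, is arylated. It comes back at 6 and makes no compound outside the list (F0).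

3. Step 1. Protodeboronation and oxidative self-coupling of the arylboronic acid may consume it faster than the copper-bound phenoxide of the ortho-methoxy phenol is arylated. The fallback sets out from 1 and is a metal-free O-arylation with bis(4-bromophenyl)iodonium trifluoromethanesulfonate (K2CO3, MeCN, 60 °C). The phenoxide binds to iodine and ligand coupling transfers one 4-bromophenyl group to oxygen. It comes back at 3 and makes no compound outside the list (F0).

**Further compounds**

F1 | step 10 | 2-(4-bromophenoxy)-4-[2-[3-(2-ethenyl-6-methoxyphenoxy)phenyl]ethyl]-1-methoxybenzene | COc1cccc(C=C)c1Oc1cccc(CCc2ccc(OC)c(Oc3ccc(Br)cc3)c2)c1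
F2 | step 10 | 9-[2-[2-[3-[2-[3-(4-bromophenoxy)-4-methoxyphenyl]ethyl]phenoxy]-3-methoxyphenyl]ethyl]-9-borabicyclo[3.3.1]nonane | COc1cccc(CCB2C3CCCC2CCC3)c1Oc1cccc(CCc2ccc(OC)c(Oc3ccc(Br)cc3)c2)c1
F0 | step 2 | none | none
F0 | step 1 | none | none
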